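The western half is read as a remodelled (R)-pulegone, whose ten carbons supply the side-chain CH(CH3), the CH2CH2 linker, the ring CH, the methylene-bearing ring carbon and the C(CH3)2 group, with both stereocentres. Vinyl conjugate addition and cleavage of the cyclohexanone C1–C6 bond unravel it into an acyclic vinyl ketone. The key step exploits that the ring CH2–CH(CH3) bond lies β,γ to the methylene-bearing carbon (a ketone until late): iron-hydride hydrogen-atom transfer turns the vinyl group on C(CH3)2 into the CH(CH3) radical, which attacks the enone CH2 (6-endo), closing the trimethylcyclohexanone ring with the methyl cis to the side chain. Copper-catalysed SN2' coupling with a farnesol-derived phosphate then creates the quaternary centre.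

Key step: step 5

Remark: the chiral ligands of steps 11 and 14 are taken in whichever antipode delivers the stated configuration, since the sense of induction in both reaction types is catalyst-controlled.

Step 1
Reactants: 1 (R)-(+)-pulegone
Product: 2 (2S,5R)-5-methyl-2-(2-methylbut-3-en-2-yl)cyclohexan-1-one (trans isomer, separated from the minor cis epimer)
Conditions: CH2=CHMgBr, CuI (10 mol%), THF, −30 to 0 °C; aqueous work-up; then KOH (cat.), EtOH, reflux
Reagents that add atoms: vinylmagnesium bromide, C=C[Mg]Br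
Why: Copper-catalysed conjugate addition of the Grignard reagent to the s-cis-locked β,β-disubstituted enone builds the quaternary carbon, and base equilibration of the epimerisable α-carbon should give mainly the trans (diequatorial, menthone-type) ketone, so that C2 (S) is set by thermodynamic control relative to the untouched C5 (R) centre of pulegone.

Step 2
Reactants: 2 (2S,5R)-5-methyl-2-(2-methylbut-3-en-2-yl)cyclohexan-1-one
Product: 4 (3R,6S)-2-hydroxy-3-methyl-6-(2-methylbut-3-en-2-yl)cyclohexan-1-one (both C2 epimers), via potassium enolate 3 (not isolated)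
Conditions: KN(SiMe3)2, THF, −78 °C; then trans-2-(phenylsulfonyl)-3-phenyloxaziridine, −78 °C; AcOH quench
Reagents that add atoms: trans-2-(phenylsulfonyl)-3-phenyloxaziridine (Davis oxaziridine), O=S(=O)(N1OC1c1ccccc1)c1ccccc1
Why: Kinetic deprotonation should occur only at the unhindered α-CH2 (the other α-carbon is tertiary and flanked by the quaternary carbon) and the enolate is hydroxylated by the N-sulfonyloxaziridine (Davis oxidation), the carbinol configuration being immaterial because this carbon becomes the aldehyde in step 4.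

Step 3
Reactants: 4 (3R,6S)-2-hydroxy-3-methyl-6-(2-methylbut-3-en-2-yl)cyclohexan-1-one
Product: 5 (3R,6S)-1-ethenyl-3-methyl-6-(2-methylbut-3-en-2-yl)cyclohexane-1,2-diol (diastereomers at C1 and C2)
Conditions: CH2=CHMgBr (3 equiv), THF, −20 °C to rt; aqueous work-up
Reagents that add atoms: vinylmagnesium bromide, C=C[Mg]Br
Why: Grignard 1,2-addition to the ketone, assisted by chelation to the neighbouring magnesium alkoxide, gives the tertiary allylic alcohol, whose configuration is immaterial because this carbon becomes the ketone in step 4.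

Step 4
Reactants: 5 (3R,6S)-1-ethenyl-3-methyl-6-(2-methylbut-3-en-2-yl)cyclohexane-1,2-diol
Product: 6 (2R,5S)-2-methyl-5-(2-methylbut-3-en-2-yl)-6-oxooct-7-enal
Conditions: Pb(OAc)4, CH2Cl2, −20 to 0 °C; filtered and used directly
Reagents that add atoms: none
Why: Criegee glycol cleavage cuts exactly the C1–C2 bond of the vicinal diol whatever its relative configuration, turning the tertiary allylic carbinol into the vinyl ketone and the secondary carbinol into the aldehyde without touching either stereocentre.

Step 5
Reactants: 6 (2R,5S)-2-methyl-5-(2-methylbut-3-en-2-yl)-6-oxooct-7-enal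
Product: 7 (2R)-2-methyl-4-[(1S,3S)-2,2,3-trimethyl-6-oxocyclohexyl]butanal
Conditions: Fe(acac)3 (30 mol%), PhSiH3 (2.5 equiv), EtOH/THF, 60 °C, high dilution
Reagents that add atoms: none
Why: Fe(acac)3 and PhSiH3 generate an iron hydride that transfers a hydrogen atom to the terminal CH2 of the vinyl group on the quaternary carbon (giving the new methyl), the resulting nucleophilic secondary radical adds to the terminal CH2 of the vinyl ketone, and the α-keto radical is reduced to the iron enolate and protonated by ethanol. The closest known reaction type is the iron-hydride-initiated reductive olefin coupling (radical Giese addition of an unactivated donor olefin to an enone), here in its intramolecular form. The cyclohexanone ring closes in the 6-endo-trig mode, expected to win over 5-exo because the carbonyl lies inside the tether and the radical attacks the polarity-matched, unsubstituted β-carbon, with the gem-dimethyl group accelerating closure. The new methyl-bearing stereocentre is controlled by the existing α-stereocentre: in the chair-like transition state the side chain and the methyl group of the radical should both sit pseudo-equatorially, which gives the 1,3-cis (1S,3S) ring. The step needs the iron hydride to engage the vinyl group and not the enone, which its preference for the electron-richer olefin and the fast intramolecular trapping should secure, and it needs the aldehyde to survive, as carbonyl groups normally do under these conditions.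

Step 6
Reactants: 7 (2R)-2-methyl-4-[(1S,3S)-2,2,3-trimethyl-6-oxocyclohexyl]butanal
Product: 8 (2S,4S)-3,3,4-trimethyl-2-[(3R)-3-methylpent-4-yn-1-yl]cyclohexan-1-one
Conditions: dimethyl (1-diazo-2-oxopropyl)phosphonate, K2CO3, MeOH, 0 °C to rt
Reagents that add atoms: dimethyl (1-diazo-2-oxopropyl)phosphonate (Ohira–Bestmann reagent), COP(=O)(OC)C(=[N+]=[N-])C(C)=O
Why: Ohira–Bestmann homologation converts the aldehyde selectively into the terminal alkyne under mild conditions that normally do not epimerise α-methyl aldehydes, leave the hindered ketone untouched and can only move the ketone α-carbon towards its more stable cis arrangement.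

Step 7
Reactants: 8 (2S,4S)-3,3,4-trimethyl-2-[(3R)-3-methylpent-4-yn-1-yl]cyclohexan-1-one
Product: 9 (3R)-3-methyl-5-[(1R,3S)-2,2,3-trimethyl-6-methylidenecyclohexyl]pent-1-yne
Conditions: Ph3PCH3Br, KN(SiMe3)2 (slightly less than 1 equiv per phosphonium salt), toluene, 80 °C
Reagents that add atoms: methyltriphenylphosphonium bromide, C[P+](c1ccccc1)(c1ccccc1)c1ccccc1.[Br-]
Why: Wittig methylenation with a ylide free of excess base at elevated temperature should overcome the hindrance of the 2-substituted 3,3-dimethylcyclohexanone without isomerising the alkyne, and any epimerisation of the α-carbon converges on the preferred cis isomer.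

Step 8
Reactants: 10 (2E,6E)-farnesol
Product: 11 tert-butyldimethyl{[(2E,6E)-3,7,11-trimethyldodeca-2,6,10-trien-1-yl]oxy}silane
Conditions: TBSCl, imidazole, DMF, rt
Reagents that add atoms: tert-butyldimethylsilyl chloride, CC(C)(C)[Si](C)(C)Cl
Why: Standard silylation protects the primary allylic alcohol as an ether that survives the oxidation, chlorination and Grignard steps.

Step 9
Reactants: 11 tert-butyldimethyl{[(2E,6E)-3,7,11-trimethyldodeca-2,6,10-trien-1-yl]oxy}silane
Product: 12 (2E,6E,10E)-12-[(tert-butyldimethylsilyl)oxy]-2,6,10-trimethyldodeca-2,6,10-trien-1-ol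
Conditions: SeO2 (cat.), t-BuOOH, salicylic acid (cat.), CH2Cl2, 0 °C to rt
Reagents that add atoms: tert-butyl hydroperoxide, CC(C)(C)OO
Why: Catalytic SeO2 allylic oxidation (ene reaction then [2,3]-sigmatropic shift) should attack the most electron-rich, terminal trisubstituted olefin at its (E)-methyl group and deliver the (E)-allylic alcohol.

Step 10
Reactants: 12 (2E,6E,10E)-12-[(tert-butyldimethylsilyl)oxy]-2,6,10-trimethyldodeca-2,6,10-trien-1-ol
Product: 13 tert-butyl{[(2E,6E,10E)-12-chloro-3,7,11-trimethyldodeca-2,6,10-trien-1-yl]oxy}dimethylsilane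
Conditions: PPh3, CCl4, 60 °C
Reagents that add atoms: carbon tetrachloride, ClC(Cl)(Cl)Cl
Why: Appel chlorination converts the primary allylic alcohol into the chloride by SN2 displacement under neutral conditions without allylic transposition.

Step 11
Reactants: 13 tert-butyl{[(2E,6E,10E)-12-chloro-3,7,11-trimethyldodeca-2,6,10-trien-1-yl]oxy}dimethylsilane
Product: 14 tert-butyldimethyl{[(2E,6E,10S)-3,7,10,11-tetramethyldodeca-2,6,11-trien-1-yl]oxy}silane
Conditions: MeMgBr (slow addition), copper thiophene-2-carboxylate (3 mol%), chiral phosphoramidite ligand (3.3 mol%), CH2Cl2, −78 °C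
Reagents that add atoms: methylmagnesium bromide, C[Mg]Br
Why: Copper-catalysed asymmetric allylic alkylation delivers the methyl group in SN2' fashion to the γ-carbon of the β-methyl-substituted allylic chloride, creating the isopropenyl group and the (10S) stereocentre under control of the chiral ligand.

Step 12
Reactants: 14 tert-butyldimethyl{[(2E,6E,10S)-3,7,10,11-tetramethyldodeca-2,6,11-trien-1-yl]oxy}silane
Product: 15 (2E,6E,10S)-3,7,10,11-tetramethyldodeca-2,6,11-trien-1-ol
Conditions: Bu4NF, THF, 0 °C to rt; aqueous work-up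
Reagents that add atoms: none
Why: Fluoride-mediated desilylation frees the primary allylic alcohol without affecting the olefins.

Step 13
Reactants: 15 (2E,6E,10S)-3,7,10,11-tetramethyldodeca-2,6,11-trien-1-ol
Product: 16 diethyl (2E,6E,10S)-3,7,10,11-tetramethyldodeca-2,6,11-trien-1-yl phosphate
Conditions: ClP(O)(OEt)2, Et3N, DMAP (cat.), CH2Cl2, 0 °C
Reagents that add atoms: diethyl chlorophosphate, CCOP(=O)(Cl)OCC
Why: Phosphorylation of the primary allylic alcohol installs the leaving group required for the copper-catalysed SN2' substitution.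

Step 14
Reactants: 9 (3R)-3-methyl-5-[(1R,3S)-2,2,3-trimethyl-6-methylidenecyclohexyl]pent-1-yne and 16 diethyl (2E,6E,10S)-3,7,10,11-tetramethyldodeca-2,6,11-trien-1-yl phosphate
Product: 18 (1R,3S)-1-[(3R,4E,6S,9E,13S)-6-ethenyl-3,6,10,13,14-pentamethylpentadeca-4,9,14-trien-1-yl]-2,2,3-trimethyl-6-methylidenecyclohexane (target), via alkenylalane 17 (not isolated)
Conditions: 9, i-Bu2AlH, hexane, 55 °C; then 16, CuCl2·2H2O (2 mol%), chiral sulfonate-bearing imidazolinium salt (N-heterocyclic carbene precursor, 2.5 mol%), THF, −15 °C; aqueous acidic work-up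
Reagents that add atoms: none
Why: Syn-hydroalumination of the terminal alkyne gives the (E)-alkenylalane, which in the copper–carbene-catalysed enantioselective allylic substitution should attack the γ-carbon of the trisubstituted (E)-allylic phosphate in SN2' fashion with retention of olefin geometry, creating the vinyl group and the quaternary (S) centre under catalyst control.

Compound list
1 | (R)-(+)-pulegone, (5R)-5-methyl-2-(propan-2-ylidene)cyclohexan-1-one | C[C@@H]1CCC(=C(C)C)C(=O)C1 | starting material
2 | (2S,5R)-5-methyl-2-(2-methylbut-3-en-2-yl)cyclohexan-1-one | C[C@@H]1CC[C@@H](C(C)(C)C=C)C(=O)C1 | intermediate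
3 | potassium (3R,6S)-3-methyl-6-(2-methylbut-3-en-2-yl)cyclohex-1-en-1-olate | C[C@@H]1CC[C@@H](C(C)(C)C=C)C([O-])=C1.[K+] | intermediate (not isolated)
4 | (3R,6S)-2-hydroxy-3-methyl-6-(2-methylbut-3-en-2-yl)cyclohexan-1-one, both C2 epimers | C[C@@H]1CC[C@@H](C(C)(C)C=C)C(=O)C1O | intermediate
5 | (3R,6S)-1-ethenyl-3-methyl-6-(2-methylbut-3-en-2-yl)cyclohexane-1,2-diol, diastereomers at C1 and C2 | C[C@@H]1CC[C@@H](C(C)(C)C=C)C(O)(C=C)C1O | intermediate
6 | (2R,5S)-2-methyl-5-(2-methylbut-3-en-2-yl)-6-oxooct-7-enal | C[C@@H](C=O)CC[C@@H](C(C)(C)C=C)C(=O)C=C | intermediate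
7 | (2R)-2-methyl-4-[(1S,3S)-2,2,3-trimethyl-6-oxocyclohexyl]butanal | O=C[C@H](C)CC[C@@H]1C(=O)CC[C@H](C)C1(C)C | intermediate
8 | (2S,4S)-3,3,4-trimethyl-2-[(3R)-3-methylpent-4-yn-1-yl]cyclohexan-1-one | C#C[C@H](C)CC[C@@H]1C(=O)CC[C@H](C)C1(C)C | intermediate
9 | (3R)-3-methyl-5-[(1R,3S)-2,2,3-trimethyl-6-methylidenecyclohexyl]pent-1-yne | C#C[C@H](C)CC[C@@H]1C(=C)CC[C@H](C)C1(C)C | intermediate
10 | (2E,6E)-farnesol | CC(C)=CCC/C(C)=C/CC/C(C)=C/CO | starting material
11 | tert-butyldimethyl{[(2E,6E)-3,7,11-trimethyldodeca-2,6,10-trien-1-yl]oxy}silane | CC(C)=CCC/C(C)=C/CC/C(C)=C/CO[Si](C)(C)C(C)(C)C | intermediate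
12 | (2E,6E,10E)-12-[(tert-butyldimethylsilyl)oxy]-2,6,10-trimethyldodeca-2,6,10-trien-1-ol | OC/C(C)=C/CC/C(C)=C/CC/C(C)=C/CO[Si](C)(C)C(C)(C)C | intermediate
13 | tert-butyl{[(2E,6E,10E)-12-chloro-3,7,11-trimethyldodeca-2,6,10-trien-1-yl]oxy}dimethylsilane | ClC/C(C)=C/CC/C(C)=C/CC/C(C)=C/CO[Si](C)(C)C(C)(C)C | intermediate
14 | tert-butyldimethyl{[(2E,6E,10S)-3,7,10,11-tetramethyldodeca-2,6,11-trien-1-yl]oxy}silane | C=C(C)[C@@H](C)CC/C(C)=C/CC/C(C)=C/CO[Si](C)(C)C(C)(C)C | intermediate
15 | (2E,6E,10S)-3,7,10,11-tetramethyldodeca-2,6,11-trien-1-ol | C=C(C)[C@@H](C)CC/C(C)=C/CC/C(C)=C/CO | intermediate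
16 | diethyl (2E,6E,10S)-3,7,10,11-tetramethyldodeca-2,6,11-trien-1-yl phosphate | C=C(C)[C@@H](C)CC/C(C)=C/CC/C(C)=C/COP(=O)(OCC)OCC | intermediate
17 | diisobutyl{(1E,3R)-3-methyl-5-[(1R,3S)-2,2,3-trimethyl-6-methylidenecyclohexyl]pent-1-en-1-yl}alane | CC(C)C[Al](CC(C)C)/C=C/[C@H](C)CC[C@@H]1C(=C)CC[C@H](C)C1(C)C | intermediate (not isolated)
18 | (1R,3S)-1-[(3R,4E,6S,9E,13S)-6-ethenyl-3,6,10,13,14-pentamethylpentadeca-4,9,14-trien-1-yl]-2,2,3-trimethyl-6-methylidenecyclohexane | C=C[C@@](C)(/C=C/[C@H](C)CC[C@@H]1C(=C)CC[C@H](C)C1(C)C)CC/C=C(\C)CC[C@H](C)C(=C)C | target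

Total step count: 14. Longest linear sequence: 8 steps (steps 1 to 7, then step 14).

Steps most likely to fail

Step 5. Hydrogen-atom transfer to, or hydride reduction of, the vinyl ketone may compete with activation of the vinyl donor, and facial selectivity in the radical attack may be insufficient, so that the methyl-bearing centre forms partly trans to the side chain. The fallback closes the same ring bond by olefin metathesis and sets the centre by hydrogenation. It sets out from 1: CuI-catalysed conjugate addition of isopropenylmagnesium bromide and base equilibration would give (2S,5R)-2-(2,3-dimethylbut-3-en-2-yl)-5-methylcyclohexan-1-one F1. Enolate hydroxylation as in step 2 would give (3R,6S)-6-(2,3-dimethylbut-3-en-2-yl)-2-hydroxy-3-methylcyclohexan-1-one F2. Allylmagnesium bromide would give (3R,6S)-6-(2,3-dimethylbut-3-en-2-yl)-3-methyl-1-(prop-2-en-1-yl)cyclohexane-1,2-diol F3, and Pb(OAc)4 cleavage would give (2R,5S)-5-(2,3-dimethylbut-3-en-2-yl)-2-methyl-6-oxonon-8-enal F4. Ring-closing metathesis with the second-generation Hoveyda–Grubbs catalyst would give (2R)-2-methyl-4-[(1S)-2,2,3-trimethyl-6-oxocyclohex-3-en-1-yl]butanal F5. Hydrogenation (H2, Pd/C, EtOAc) from the face opposite the side chain would return to the route at 7.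

Step 14. Hydroalumination of the branched alkyne may be incomplete or unselective, an isobutyl group may transfer or SN2 attack may compete, and catalyst control may be eroded by the stereocentre of the alkenylalane, lowering facial selectivity at the quaternary carbon. The fallback uses a slimmer sp-carbon nucleophile and makes the E-olefin by reduction. It sets out from 9 and 16: 9 would be metalated with i-Bu2AlH and catalytic Et3N to diisobutyl{(3R)-3-methyl-5-[(1R,3S)-2,2,3-trimethyl-6-methylidenecyclohexyl]pent-1-yn-1-yl}alane F6. The copper–carbene-catalysed SN2' substitution of 16 with this reagent would give the 1,4-enyne (1R,3S)-1-[(3R,6S,9E,13S)-6-ethenyl-3,6,10,13,14-pentamethylpentadeca-9,14-dien-4-yn-1-yl]-2,2,3-trimethyl-6-methylidenecyclohexane F7. Dissolving-metal reduction (Na, NH3/THF, −78 to −33 °C) of the isolated alkyne to the (E)-olefin would arrive at 18.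

Step 11. SN2 attack at the primary carbon may compete with SN2' delivery, and enantiofacial discrimination may be low for this aliphatic β-methyl allylic chloride. The fallback replaces catalyst control by reagent-controlled epoxidation and stereospecific epoxide opening. It sets out from 12: Sharpless asymmetric epoxidation (Ti(Oi-Pr)4, D-(−)-diethyl tartrate, t-BuOOH) would give {(2R,3R)-3-[(3E,7E)-9-[(tert-butyldimethylsilyl)oxy]-3,7-dimethylnona-3,7-dien-1-yl]-2-methyloxiran-2-yl}methanol F8. Me2CuLi would open the epoxide at the less substituted carbon with inversion to give (2S,3S,6E,10E)-12-[(tert-butyldimethylsilyl)oxy]-2,3,6,10-tetramethyldodeca-6,10-diene-1,2-diol F9. 1,1'-Thiocarbonyldiimidazole would give the cyclic thionocarbonate of this diol F10, and Corey–Winter elimination (P(OMe)3, heat) would form the isopropenyl group and return to the route at 14.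

Further compounds
F1 | step 5 | (2S,5R)-2-(2,3-dimethylbut-3-en-2-yl)-5-methylcyclohexan-1-one | C[C@@H]1CC[C@@H](C(C)(C)C(C)=C)C(=O)C1
F2 | step 5 | (3R,6S)-6-(2,3-dimethylbut-3-en-2-yl)-2-hydroxy-3-methylcyclohexan-1-one, both C2 epimers | C[C@@H]1CC[C@@H](C(C)(C)C(C)=C)C(=O)C1O
F3 | step 5 | (3R,6S)-6-(2,3-dimethylbut-3-en-2-yl)-3-methyl-1-(prop-2-en-1-yl)cyclohexane-1,2-diol, diastereomers at C1 and C2 | C[C@@H]1CC[C@@H](C(C)(C)C(C)=C)C(O)(CC=C)C1O
F4 | step 5 | (2R,5S)-5-(2,3-dimethylbut-3-en-2-yl)-2-methyl-6-oxonon-8-enal | C[C@@H](C=O)CC[C@@H](C(C)(C)C(C)=C)C(=O)CC=C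
F5 | step 5 | (2R)-2-methyl-4-[(1S)-2,2,3-trimethyl-6-oxocyclohex-3-en-1-yl]butanal | O=C[C@H](C)CC[C@@H]1C(=O)CC=C(C)C1(C)C
F6 | step 14 | diisobutyl{(3R)-3-methyl-5-[(1R,3S)-2,2,3-trimethyl-6-methylidenecyclohexyl]pent-1-yn-1-yl}alane | CC(C)C[Al](CC(C)C)C#C[C@H](C)CC[C@@H]1C(=C)CC[C@H](C)C1(C)C
F7 | step 14 | (1R,3S)-1-[(3R,6S,9E,13S)-6-ethenyl-3,6,10,13,14-pentamethylpentadeca-9,14-dien-4-yn-1-yl]-2,2,3-trimethyl-6-methylidenecyclohexane | C=C[C@@](C)(C#C[C@H](C)CC[C@@H]1C(=C)CC[C@H](C)C1(C)C)CC/C=C(\C)CC[C@H](C)C(=C)C
F8 | step 11 | {(2R,3R)-3-[(3E,7E)-9-[(tert-butyldimethylsilyl)oxy]-3,7-dimethylnona-3,7-dien-1-yl]-2-methyloxiran-2-yl}methanol | OC[C@@]1(C)O[C@@H]1CC/C(C)=C/CC/C(C)=C/CO[Si](C)(C)C(C)(C)C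
F9 | step 11 | (2S,3S,6E,10E)-12-[(tert-butyldimethylsilyl)oxy]-2,3,6,10-tetramethyldodeca-6,10-diene-1,2-diol | OC[C@@](C)(O)[C@@H](C)CC/C(C)=C/CC/C(C)=C/CO[Si](C)(C)C(C)(C)C
F10 | step 11 | cyclic thionocarbonate (1,3-dioxolane-2-thione) of diol F9 | S=C1OC[C@@](C)(O1)[C@@H](C)CC/C(C)=C/CC/C(C)=C/CO[Si](C)(C)C(C)(C)C
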